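## Structural features

Labdane numbering is used for the target and all intermediates: decalin C1–C10 (rings A and B), C17 on C8, C18 and C19 on C4, C20 on C10, side chain C11–C16 with C15 the lactone carbonyl. The target is a trans-decalin (5α-H, 10β-CH3) whose C9 is the spiro atom of a tetrahydrofuran (ring C: C9, C11, C12, C13, O) and whose C13 is in turn the spiro atom of a γ-lactone (ring D: C13, C14, C15, O, C16). Five contiguous stereocentres lie on ring B, namely C5, quaternary C10, fully substituted C9 (oxygen axial and α, C11 equatorial and β), C8 (equatorial α-CH3) and C7 (equatorial β-OH) beside the C6 ketone, while the sixth, C13 (R), is insulated from them by the ring-C oxygen and the C11–C12 bridge. Fragile groups are the C6/C7 α-ketol (epimerisation at C7 and C5, acyloin shift), the C13–O bond, which is β to the lactone carbonyl and can open by retro-oxa-Michael reaction under base, and both tertiary ether C–O bonds under acid. The real difficulty is C13: its two arms C14 and C16 differ only at the far side of ring D, and it looks at a nearly mirror-symmetric neighbourhood around C9 (C8 with equatorial C17 against C10 with equatorial C1), so neither substrate bias nor equilibration can be expected to set it; C9, wedged between quaternary C10 and C8, comes second. The key step exploits the fact that C13 carries the C9 oxygen and two one-carbon arms that meet at C15, so that rings C and D together are a tertiary alcohol, a 2-methylidenepropane-1,3-diyl unit and one molecule of carbon monoxide; they are closed in one palladium-catalysed oxidative carbonylation that creates C13 while its arms are still an alkene CH2 and a CH2OH. Ring B with C6=O, C9=O, C17 and C20 maps onto a 2,6-dimethylated benzoquinone, which is used to build the decalin.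

## Logic of the disconnections

15 ⇒ 13 (through 14). Bond cut: C7–O. The α-ketol is the most fragile group, so its hydroxyl is introduced last and needs no protecting group. C7 is the only unhindered enolisable position of the C6 ketone. Gain: one stereocentre and one oxygen fewer in every earlier intermediate. Demand: oxygen must arrive on the β face of C7, which the syn-axial C9–O bond on the α face should enforce, and the base must leave the β-alkoxy lactone intact.

13 ⇒ 12. No skeletal bond is cut; C6 is taken back to the alcohol level. The organolithium that forges C11–C12 cannot coexist with a ketone, so C6 travels as a hydroxyl from 7 to 12. Demand: in 12 this must be the only free hydroxyl, which the key step guarantees by consuming the other two.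

12 ⇒ 11 + carbon monoxide (key disconnection). Bonds cut: O9–C13, C14–C15 and C15–O16. Rings C and D and the stereocentre C13 disappear together, C15 is returned to carbon monoxide, and 11 has stereocentres only on the decalin. Demand: Markovnikov 5-exo oxypalladation by a hindered tertiary alcohol, CO insertion into an alkylpalladium that cannot β-eliminate, capture of the acylpalladium by O16, and control of the alkene face by a chiral ligand.

11 ⇒ 8 + 9 (through 10). Bond cut: C11–C12, the only CH2–CH2 bond of the side chain. The C9–O bond is already present in 8 as an oxirane and becomes the 9α-hydroxyl on opening. Gain: the whole C12–C13(=C14)–C16 unit is the commercial four-carbon alcohol 9. Demand: SN2 attack at the hindered oxirane CH2 must outrun base-induced elimination.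

8 ⇒ 7 ⇒ 6 ⇒ 5. Bonds cut: the C9–O oxirane bond and the C9=C11 bond; C6 is carried as the alcohol in 7. Epoxidation anti to C20 sets C9. Gain: 5 is a simple dione with three stereocentres. Demand: olefination of C9=O in preference to C6=O in 5, and α-face epoxidation of 7.

5 ⇒ 3 (through 4). No skeletal bond is cut; two alkenes and two stereocentres (C5, C8) are removed. Both centres are α to a carbonyl and are set by equilibration once C10 is fixed. Demand: the trans-fused 8α-methyl isomer must be the thermodynamic one.

3 ⇒ 1 + 2. Bonds cut: C1–C10 and C4–C5 (ring A, by Diels–Alder reaction). Gain: two achiral commercial compounds; 1 supplies ring B with both carbonyls and both methyls in place, 2 supplies the gem-dimethyl carbon. Demand: regiochemistry (CH2 terminus of 2 to the methyl-bearing carbon of 1), enantioface control at C10 by the catalyst, and sufficient reactivity of a diene with a Z-methyl group.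

## Other disconnections considered

Alternative 1: Cut O9–C13 alone. Forward key step: intramolecular oxa-Michael addition of the 9α-hydroxyl of hydroxy butenolide A1 to C13. This is the first route that comes to mind. It is set aside because in A1 both arms of C13 are already tied into the planar butenolide. Its two faces meet the near-symmetric surroundings of C9, the addition is reversible, and no reagent takes part, so C13 would be expected to form without useful control. A1 must also be assembled with its complete six-carbon side chain, which costs more steps than the one-step union of 8 with 9 followed by carbon monoxide.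

Alternative 2: Delete the ring-D oxygen, i.e. cut O–C16 to reach spiro cyclobutanone A2, in which C13 is not yet a stereocentre. Forward key step: catalytic desymmetrising Baeyer–Villiger oxygen insertion. A2 would come from exocyclic enol ether A3 by dichloroketene [2+2] cycloaddition and dechlorination, and A3 from spiro lactone A4 by carbonyl methylenation. The idea is sound, but it needs four to five operations after C9 is set where the chosen plan needs two. Making A4 by SmI2-mediated ketyl–acrylate coupling on a C9 ketone would bond carbon from the axial α face, the wrong sense at C9. The oxidation catalyst would have to tell O from CH2 on a spiro ring. A 3-alkoxycyclobutanone is also prone to Lewis-acid-induced C13–C14 cleavage.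

Alternative 3: Cut O–C9 with reversed roles. Forward key step: oxa-Michael addition of the C13 hydroxyl of enone A5 (C13 bought by asymmetric epoxidation of a 2-substituted allylic alcohol) to C9 of the ring-B 8-en-7-one, giving ketone A6. Axial α attack at C9 and equilibration of C8 are plausible, and C13 would be secure. However, the carbonyl ends at C7, so a 1,2-transposition to the 6-oxo-7β-hydroxy pattern must follow in the presence of the base-labile β-alkoxy lactone. Addition of a tertiary alkoxide to a fully substituted β-carbon next to quaternary C10 is also likely to be thermodynamically unfavourable. The side-chain fragment alone would take as many steps as the whole chosen endgame.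

Key step: step 7

Assumption: the absolute sense of induction of the oxazaborolidinium catalyst (step 1) and of the bis(isoxazoline) ligand (step 7) is taken as written; should either prove opposite, its mirror-image form is used instead.

## Route

Step 1
Reactants: 1 2,6-dimethyl-1,4-benzoquinone; 2 4-methylpenta-1,3-diene
Product: 3 (4aR,8aS)-2,5,5,8a-tetramethyl-4a,5,8,8a-tetrahydronaphthalene-1,4-dione (cis-fused; labdane locants: 5β-H, 10β-CH3, alkenes C2=C3 and C7=C8)
Conditions: oxazaborolidinium triflimide from (R)-α,α-diphenylprolinol, o-tolylboroxine and Tf2NH (20 mol %), CH2Cl2, −78 to −40 °C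
Reagents that add atoms: none
Why: Catalytic enantioselective Diels–Alder reaction of a quinone: the chiral Lewis acid binds the unhindered carbonyl (future C6=O), the nucleophilic CH2 terminus of 2 bonds to the methyl-bearing β-carbon (C1–C10, quaternary C10) and the CMe2 terminus to the CH carbon (C4–C5), a regiochemistry favoured both sterically and electronically and still obtained if bond formation is highly asynchronous. Endo addition gives the cis ring fusion; the catalyst-exposed face sets C10 (S), the only stereocentre of 3 that has to persist.

Step 2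
Reactants: 3 (4aR,8aS)-2,5,5,8a-tetramethyl-4a,5,8,8a-tetrahydronaphthalene-1,4-dione
Product: 5 (2R,4aS,8aS)-2,5,5,8a-tetramethyloctahydronaphthalene-1,4-dione (trans-fused 8α-methyl 6,9-dione), via cis-fused saturated dione 4 (not isolated)
Conditions: H2 (3 atm), 10% Pd/C, EtOAc, rt; filter; then NaOMe (0.3 equiv), MeOH, rt
Reagents that add atoms: none
Why: Heterogeneous hydrogenation saturates the ene-dione bond C7=C8 and the ring-A alkene. Methoxide then epimerises C5 (α to C6=O) to the trans-decalin and C8 (α to C9=O) to the equatorial 8α-methyl, which avoids a 1,3-diaxial clash with C20, so both centres are set by thermodynamic control relayed from C10.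

Step 3
Reactants: 5 (2R,4aS,8aS)-2,5,5,8a-tetramethyloctahydronaphthalene-1,4-dione
Product: 6 (3R,4aS,8aS)-3,4a,8,8-tetramethyl-4-methylideneoctahydronaphthalen-1(2H)-one (6-oxo; C9=C11H2)
Conditions: Zn, CH2Br2, TiCl4, THF–CH2Cl2, 0 °C to rt
Reagents that add atoms: dibromomethane, BrCBr
Why: Takai–Lombardo methylenation, a non-basic carbonyl olefination that does not epimerise C8 or C5. C9=O offers an open axial α trajectory, whereas C6=O is screened on the β face by the syn-axial C19 and C20 methyls and on the α side by the peri C18 methyl, so mono-olefination at C9 is expected.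

Step 4
Reactants: 6 (3R,4aS,8aS)-3,4a,8,8-tetramethyl-4-methylideneoctahydronaphthalen-1(2H)-one
Product: 7 (1R,3R,4aS,8aS)-3,4a,8,8-tetramethyl-4-methylidenedecahydronaphthalen-1-ol (6β-OH; C9=C11H2)
Conditions: LiAlH4, THF, 0 °C
Reagents that add atoms: none
Why: Hydride reduction masks the ketone before the organolithium step. Delivery from the open α face should give the axial 6β-alcohol; its configuration is immaterial because C6 is re-oxidised in step 8.

Step 5
Reactants: 7 (1R,3R,4aS,8aS)-3,4a,8,8-tetramethyl-4-methylidenedecahydronaphthalen-1-ol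
Product: 8 (5S,6R,8R,9R,10S)-9α,11-epoxy-12,13,14,15,16-pentanorlabdan-6β-ol (spiro-oxirane on C9, oxygen axial and α)
Conditions: mCPBA, NaHCO3, CH2Cl2, 0 °C
Reagents that add atoms: 3-chloroperoxybenzoic acid, OOC(=O)c1cccc(Cl)c1
Why: Prilezhaev epoxidation of the exocyclic alkene from the α face, anti to the axial C20 methyl on the adjacent carbon. This places the oxirane oxygen axial (9α) and C11 equatorial (β) and so sets C9 (R).

Step 6
Reactants: 8 (5S,6R,8R,9R,10S)-9α,11-epoxy-12,13,14,15,16-pentanorlabdan-6β-ol; 9 2-methylprop-2-en-1-ol
Product: 11 (5S,6R,8R,9R,10S)-15-norlabd-13(14)-ene-6β,9α,16-triol, via dilithiated 2-methylprop-2-en-1-ol 10 (not isolated)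
Conditions: 9 (4 equiv), nBuLi (8 equiv), TMEDA, Et2O–hexane, 0 °C to rt; then 8, THF, −20 °C to rt; aq NH4Cl
Reagents that add atoms: none
Why: SN2 opening of the 1,1-disubstituted oxirane at its CH2 terminus (C11) by the allylic carbanion of the alkoxide-allyl dianion forms C11–C12. The C9–O bond is untouched, so the 9α configuration is retained and no new stereocentre arises; the excess dianion compensates for the free 6-OH.

Step 7
Reactants: 11 (5S,6R,8R,9R,10S)-15-norlabd-13(14)-ene-6β,9α,16-triol
Product: 12 (5S,6R,8R,9R,10S,13R)-9α,13-epoxy-6β-hydroxylabdan-15,16-olide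
Conditions: Pd(OCOCF3)2 (10 mol %), (M,S,S)-iPr-SPRIX spiro bis(isoxazoline) ligand (12 mol %), p-benzoquinone (2 equiv), CO (1 atm), CH2Cl2, 0 °C to rt
Reagents that add atoms: carbon monoxide, [C-]#[O+]
Why: Intramolecular oxidative alkoxycarbonylation (Wacker-type oxypalladation, CO insertion, acyl substitution), the known hydroxycyclisation–carbonylation–lactonisation of unsaturated diols, applied here to a 1,1-disubstituted alkene so that the two new rings end up spiro instead of fused. Divalent palladium binds the only alkene (C13=C14) and the tertiary 9α-OH adds to C13 in a 5-exo-trig, Markovnikov sense, which closes ring C and creates C13. The resulting C14–Pd bond has no β-hydrogen because C13 is fully substituted, so CO insertion is its only outlet; the acylpalladium (C15) is then captured by O16 in a 5-exo-trig acyl substitution that closes ring D and releases zerovalent palladium, which p-benzoquinone reoxidises. Chemoselectivity follows from ring size: only O9 can reach C13 and only O16 can reach C15 through five-membered transition states, and the 6β-OH can reach neither. C13 is the one new stereocentre; the substrate offers little bias because C13 faces a nearly mirror-symmetric environment around C9 (C8 with equatorial C17 against C10 with equatorial C1), so the alkene face is chosen by the chiral bis(isoxazoline) ligand on palladium. This reagent control is possible because at this moment the two arms of C13 are as different as they will ever be, a metal-bound CH2 (C14) and a free CH2OH (C16), whereas in the finished lactone they are nearly equivalent. The step therefore needs face selectivity (ligand), exo regioselectivity (the more substituted alkene carbon) and freedom from elimination (no β-H), each secured as stated.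

Step 8
Reactants: 12 (5S,6R,8R,9R,10S,13R)-9α,13-epoxy-6β-hydroxylabdan-15,16-olide
Product: 13 (5S,8R,9R,10S,13R)-9α,13-epoxy-6-oxolabdan-15,16-olide
Conditions: Dess–Martin periodinane, NaHCO3, CH2Cl2, rt
Reagents that add atoms: none
Why: Dess–Martin oxidation of the only free hydroxyl (axial, secondary). The buffered neutral conditions should leave the trans ring fusion at C5, the β-alkoxy lactone and both tertiary ethers untouched.

Step 9
Reactants: 13 (5S,8R,9R,10S,13R)-9α,13-epoxy-6-oxolabdan-15,16-olide
Product: 15 (5S,7R,8R,9R,10S,13R)-9α,13-epoxy-7β-hydroxy-6-oxolabdan-15,16-olide (CNP0291402.1), via potassium 6(7)-enolate 14 (not isolated)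
Conditions: KN(SiMe3)2 (1.05 equiv), THF, −78 °C; then 2-(phenylsulfonyl)-3-phenyloxaziridine (1.3 equiv), −78 °C; aq NH4Cl at −78 °C
Reagents that add atoms: 2-(phenylsulfonyl)-3-phenyloxaziridine (racemic), O=S(=O)(N1OC1c1ccccc1)c1ccccc1
Why: Kinetic enolisation of the ketone toward C7 (C5 is tertiary and buried beside C4; ketone α-H is more acidic than lactone α-H) followed by electrophilic enolate hydroxylation with an N-sulfonyloxaziridine. The α face of C7 is blocked by the syn-axial C9–O bond, so oxygen should be delivered from the β face to give the equatorial 7β-OH (7R), which is also the more stable epimer.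

## Compound list

1 | 2,6-dimethyl-1,4-benzoquinone | CC1=CC(=O)C=C(C)C1=O | starting material
2 | 4-methylpenta-1,3-diene | C=CC=C(C)C | starting material
3 | (4aR,8aS)-2,5,5,8a-tetramethyl-4a,5,8,8a-tetrahydronaphthalene-1,4-dione (cis-fused cycloadduct) | CC1=CC(=O)[C@@H]2C(C)(C)C=CC[C@]2(C)C1=O | intermediate
4 | (2R,4aR,8aS)-2,5,5,8a-tetramethyloctahydronaphthalene-1,4-dione (cis-fused, not isolated) | C[C@@H]1CC(=O)[C@@H]2C(C)(C)CCC[C@]2(C)C1=O | intermediate
5 | (2R,4aS,8aS)-2,5,5,8a-tetramethyloctahydronaphthalene-1,4-dione (trans-fused, 8α-methyl) | C[C@@H]1CC(=O)[C@H]2C(C)(C)CCC[C@]2(C)C1=O | intermediate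
6 | (3R,4aS,8aS)-3,4a,8,8-tetramethyl-4-methylideneoctahydronaphthalen-1(2H)-one | C[C@@H]1CC(=O)[C@H]2C(C)(C)CCC[C@]2(C)C1=C | intermediate
7 | (1R,3R,4aS,8aS)-3,4a,8,8-tetramethyl-4-methylidenedecahydronaphthalen-1-ol (6β-OH) | C[C@@H]1C[C@@H](O)[C@H]2C(C)(C)CCC[C@]2(C)C1=C | intermediate
8 | (5S,6R,8R,9R,10S)-9α,11-epoxy-12,13,14,15,16-pentanorlabdan-6β-ol | C[C@@H]1C[C@@H](O)[C@H]2C(C)(C)CCC[C@]2(C)[C@@]12CO2 | intermediate
9 | 2-methylprop-2-en-1-ol | C=C(C)CO | starting material
10 | dilithiated 2-methylprop-2-en-1-ol (alkoxide-allyl dianion, not isolated) | [Li]CC(=C)CO[Li] | intermediate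
11 | (5S,6R,8R,9R,10S)-15-norlabd-13(14)-ene-6β,9α,16-triol | C[C@@H]1C[C@@H](O)[C@H]2C(C)(C)CCC[C@]2(C)[C@@]1(O)CCC(=C)CO | intermediate
12 | (5S,6R,8R,9R,10S,13R)-9α,13-epoxy-6β-hydroxylabdan-15,16-olide | C[C@@H]1C[C@@H](O)[C@H]2C(C)(C)CCC[C@]2(C)[C@@]12CC[C@@]1(COC(=O)C1)O2 | intermediate
13 | (5S,8R,9R,10S,13R)-9α,13-epoxy-6-oxolabdan-15,16-olide | C[C@@H]1CC(=O)[C@H]2C(C)(C)CCC[C@]2(C)[C@@]12CC[C@@]1(COC(=O)C1)O2 | intermediate
14 | potassium 6(7)-enolate of 13 (not isolated) | C[C@@H]1C=C([O-])[C@H]2C(C)(C)CCC[C@]2(C)[C@@]12CC[C@@]1(COC(=O)C1)O2.[K+] | intermediate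
15 | (5S,7R,8R,9R,10S,13R)-9α,13-epoxy-7β-hydroxy-6-oxolabdan-15,16-olide (CNP0291402.1) | C[C@@H]1[C@@H](O)C(=O)[C@H]2C(C)(C)CCC[C@]2(C)[C@@]12CC[C@@]1(COC(=O)C1)O2 | target

## Step count and least certain steps

Total step count: 9. Longest linear sequence: 9 steps (1 to 15; 9 enters at step 6).

Step 7 (key step). Most likely failure: insufficient discrimination of the alkene faces in the oxypalladation, because the hindered tertiary alkoxide may react through a ligand-free pathway, or oxypalladation so slow that palladium precipitates before turnover. Fallback (stereocontrol by recycling instead of by ligand): setting out from 11, the ligand-free oxycarbonylation (PdCl2, CuCl2, NaOAc, AcOH, CO) should give 12 together with its C13 epimer, (5S,6R,8R,9R,10S,13S)-9α,13-epoxy-6β-hydroxylabdan-15,16-olide F1. After separation, F1 is treated with DBU, which opens it by retro-oxa-Michael reaction to 6β,9α-dihydroxylabd-13-en-15,16-olide F2 and lets it close again to both epimers. Repeated separation and equilibration funnel the material to 12, where the route is rejoined.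

Step 1. Most likely failure: slow cycloaddition because the Z-methyl group of 2 disfavours the s-cis conformer, with acid-induced oligomerisation of the diene competing, and erosion of enantioselectivity if an uncatalysed pathway takes over at the higher temperature then required. Fallback (a more nucleophilic diene, the extra oxygen removed afterwards), setting out from 1 and returning at 5: commercial 4-methylpent-3-en-2-one F3 is converted by soft enolisation (iPr3SiOTf, Et3N) into 4-methyl-2-(triisopropylsilyloxy)penta-1,3-diene F4. Under the same oxazaborolidinium catalysis, F4 adds to 1 (concertedly or as a double Michael addition) to give (5R,10S)-2-(triisopropylsilyloxy)-11,12,13,14,15,16-hexanorlabda-2,7-diene-6,9-dione F5. Hydrogenation of C7=C8 (H2, Pd/C), cleavage of the enol ether (Bu4NF) and NaOMe equilibration, telescoped, give (5S,8R,10S)-11,12,13,14,15,16-hexanorlabdane-2,6,9-trione F6. Its unhindered C2 ketone alone is converted into the 2,2-(ethane-1,2-diyldithio) derivative F7 (ethane-1,2-dithiol, BF3·OEt2), and desulfurisation with Raney Ni gives 5.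

Step 3. Most likely failure: loss of chemoselectivity (olefination at C6 as well) or no reaction at the hindered C9 carbonyl. Fallback (differentiation by regioselective enolisation instead of by steric shielding), setting out from 5 and returning at 6: kinetic deprotonation at C7 (LiN(SiMe3)2, THF, −78 °C, then tBuMe2SiCl) masks C6=O as (5S,8R,10S)-6-(tert-butyldimethylsilyloxy)-11,12,13,14,15,16-hexanorlabd-6-en-9-one F8. Wittig methylenation of the only remaining carbonyl (Ph3PCH3Br, KOtBu, toluene, 80 °C) gives (5S,8R,10S)-6-(tert-butyldimethylsilyloxy)-12,13,14,15,16-pentanorlabda-6,9(11)-diene F9, and Bu4NF returns ketone 6.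

Step 6. Most likely failure: base-induced isomerisation of the oxirane to an allylic alcohol (deprotonation at C8 with opening of the C9–O bond), or failure of the SN2 attack at the hindered CH2. Fallback (radical instead of anionic C11–C12 bond formation), setting out from 7 and returning at 11: N-iodosuccinimide in aqueous acetone, with water attacking C9 axially from the α face of the iodonium ion, gives (5S,6R,8R,9R,10S)-11-iodo-12,13,14,15,16-pentanorlabdane-6β,9α-diol F10. Its primary iodide is then allylated under tin-radical chain conditions (AIBN, benzene, 80 °C) with 2-[(tributylstannyl)methyl]prop-2-en-1-ol F11, itself made from 10 and Bu3SnCl, to give 11.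

Step 9. Most likely failure: competing deprotonation at the lactone α-carbon C14 followed by E1cB opening of the C13–O bond (loss of C13 integrity), insufficient β-face selectivity at C7, or acyloin shift if the alkoxide is allowed to warm. Fallback (base-free Rubottom oxidation), setting out from 13 and returning at 15: soft enolisation (Me3SiOTf, Et3N, CH2Cl2, 0 °C) gives (5S,8R,9R,10S,13R)-9α,13-epoxy-6-(trimethylsilyloxy)labd-6-en-15,16-olide F12. Epoxidation with dimethyldioxirane (acetone, −40 °C) and silyl migration give (5S,7R,8R,9R,10S,13R)-9α,13-epoxy-6-oxo-7β-(trimethylsilyloxy)labdan-15,16-olide F13, and AcOH–H2O–THF releases 15.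

## Further compounds

F1 | step 7 | (5S,6R,8R,9R,10S,13S)-9α,13-epoxy-6β-hydroxylabdan-15,16-olide | C[C@@H]1C[C@@H](O)[C@H]2C(C)(C)CCC[C@]2(C)[C@@]12CC[C@]1(COC(=O)C1)O2
F2 | step 7 | (5S,6R,8R,9R,10S)-6β,9α-dihydroxylabd-13-en-15,16-olide | C[C@@H]1C[C@@H](O)[C@H]2C(C)(C)CCC[C@]2(C)[C@@]1(O)CCC1=CC(=O)OC1
F3 | step 1 | 4-methylpent-3-en-2-one | CC(C)=CC(C)=O
F4 | step 1 | 4-methyl-2-(triisopropylsilyloxy)penta-1,3-diene | C=C(O[Si](C(C)C)(C(C)C)C(C)C)C=C(C)C
F5 | step 1 | (5R,10S)-2-(triisopropylsilyloxy)-11,12,13,14,15,16-hexanorlabda-2,7-diene-6,9-dione | CC1=CC(=O)[C@@H]2C(C)(C)C=C(O[Si](C(C)C)(C(C)C)C(C)C)C[C@]2(C)C1=O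
F6 | step 1 | (5S,8R,10S)-11,12,13,14,15,16-hexanorlabdane-2,6,9-trione | C[C@@H]1CC(=O)[C@H]2C(C)(C)CC(=O)C[C@]2(C)C1=O
F7 | step 1 | (5S,8R,10S)-2,2-(ethane-1,2-diyldithio)-11,12,13,14,15,16-hexanorlabdane-6,9-dione | C[C@@H]1CC(=O)[C@H]2C(C)(C)CC3(SCCS3)C[C@]2(C)C1=O
F8 | step 3 | (5S,8R,10S)-6-(tert-butyldimethylsilyloxy)-11,12,13,14,15,16-hexanorlabd-6-en-9-one | C[C@@H]1C=C(O[Si](C)(C)C(C)(C)C)[C@H]2C(C)(C)CCC[C@]2(C)C1=O
F9 | step 3 | (5S,8R,10S)-6-(tert-butyldimethylsilyloxy)-12,13,14,15,16-pentanorlabda-6,9(11)-diene | C[C@@H]1C=C(O[Si](C)(C)C(C)(C)C)[C@H]2C(C)(C)CCC[C@]2(C)C1=C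
F10 | step 6 | (5S,6R,8R,9R,10S)-11-iodo-12,13,14,15,16-pentanorlabdane-6β,9α-diol | C[C@@H]1C[C@@H](O)[C@H]2C(C)(C)CCC[C@]2(C)[C@@]1(O)CI
F11 | step 6 | 2-[(tributylstannyl)methyl]prop-2-en-1-ol | C=C(CO)C[Sn](CCCC)(CCCC)CCCC
F12 | step 9 | (5S,8R,9R,10S,13R)-9α,13-epoxy-6-(trimethylsilyloxy)labd-6-en-15,16-olide | C[C@@H]1C=C(O[Si](C)(C)C)[C@H]2C(C)(C)CCC[C@]2(C)[C@@]12CC[C@@]1(COC(=O)C1)O2
F13 | step 9 | (5S,7R,8R,9R,10S,13R)-9α,13-epoxy-6-oxo-7β-(trimethylsilyloxy)labdan-15,16-olide | C[C@@H]1[C@@H](O[Si](C)(C)C)C(=O)[C@H]2C(C)(C)CCC[C@]2(C)[C@@]12CC[C@@]1(COC(=O)C1)O2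
A1 | alternative 1 | (5S,8R,9R,10S)-9α-hydroxy-6-oxolabd-13-en-15,16-olide | C[C@@H]1CC(=O)[C@H]2C(C)(C)CCC[C@]2(C)[C@@]1(O)CCC1=CC(=O)OC1
A2 | alternative 2 | C13-spiro cyclobutanone: 6-oxo-8α-methyl trans-decalin whose C9 (oxygen α) is the spiro atom of a 5-oxaspiro[3.4]octan-2-one | C[C@@H]1CC(=O)[C@H]2C(C)(C)CCC[C@]2(C)[C@@]12CCC1(CC(=O)C1)O2
A3 | alternative 2 | 9α,13-epoxy-15,16-dinorlabd-13(14)-en-6-one (exocyclic enol ether) | C[C@@H]1CC(=O)[C@H]2C(C)(C)CCC[C@]2(C)[C@@]12CCC(=C)O2
A4 | alternative 2 | 6-oxo-14,15,16-trinorlabdan-13,9α-olide (C9 spiro γ-lactone) | C[C@@H]1CC(=O)[C@H]2C(C)(C)CCC[C@]2(C)[C@@]12CCC(=O)O2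
A5 | alternative 3 | (5S,10S,13R)-13-hydroxy-7-oxolabd-8-en-15,16-olide | CC1=C(CC[C@]2(O)COC(=O)C2)[C@@]3(C)CCCC(C)(C)[C@@H]3CC1=O
A6 | alternative 3 | 9α,13R-epoxy-8α-methyl-7-oxolabdan-15,16-olide | C[C@@H]1C(=O)C[C@H]2C(C)(C)CCC[C@]2(C)[C@@]12CC[C@@]1(COC(=O)C1)O2
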